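An excess is a poor thing to carry from one sample to the next flask. The grey run gives 96.6 % after 1.67 d and 68.8 % after 8.00 d. So we keep books on the charge and carry a fraction left.

| setting | grey | amber | blue | flask |
|---|---|---|---|---|
| left-handed substrate | 0.70 M | 1.1 M | 0.50 M | 0.50 M |
| right-handed substrate | 0.70 M | 1.1 M | 0.50 M | 0.50 M |
| gas | 19 mM (held) | 19 mM (held) | 19 mM (held) | 19 mM (held) |
| catalyst | 12 mM | 12 mM | 24 mM | 12 mM |
| remark | run made earlier | run made earlier | run made earlier |  |
| time |  |  |  | 10 d |

- grey (time / d: left-handed product / %, right-handed product / %): 1.67: 51.3, 0.9; 3.00: 48.1, 2.5; 5.00: 47.2, 7.0; 6.00: 49.0, 6.5; 8.00: 50.9, 9.4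
- amber (time / d: left-handed product / %, right-handed product / %): 0.625: 20.6, 1.2; 1.25: 38.1, 0.1; 2.50: 49.6, 2.9; 4.00: 48.4, 3.3; 8.00: 49.5, 9.9
- blue (time / d: left-handed product / %, right-handed product / %): 0.625: 40.0, 0.4; 2.08: 49.5, 3.3; 4.00: 48.6, 9.4; 6.00: 51.5, 12.3; 8.00: 49.2, 16.5

(scatter of a reading: 1 percentage point)

- catalyst is single-handed; left-handed substrate and right-handed substrate are mirror images of each other, charged as a racemate, each of them at the stated concentration
- the numbers in the tables scatter by 1 percentage point (one standard deviation)
- at the start none of the gas is in solution
- an excess is the difference of the two amounts in percent of their sum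
- an excess is below zero if the other one leads

1. excess of left-handed product over right-handed product in the product at 5.0 h
2. excess of left-handed product over right-handed product in the product at 10 d
3. part of the left-handed substrate and right-handed substrate charged together that has reacted at 10 d

The first entry is the left-handed substrate, the limiting reagent of the fast channel. It holds 50.0 % of the charge, and the left-handed product levels off there, at 49.5 % in the amber run.

The second entry is the right-handed substrate, which we treat as pseudo-first-order. A reading of right-handed product, doubled, is the part of that substrate consumed. From the mean of the last grey and amber readings, both at 12 mM catalyst and taken at 8.00 d, we take the logarithm of charged over remaining right-handed substrate, divided by the clock from zero. This is the fraction-left constant, 0.0268 d⁻¹. The blue run, with twice the catalyst and a smaller substrate charge, reads 0.0501 d⁻¹, about twice as much. The grey and amber runs, with 0.70 M and 1.1 M of each substrate, read 9.4 % and 9.9 % of right-handed product at that same time, so we scale the constant with [catalyst].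

Our books for the flask at 10 d:

right-handed substrate left, of its charge: 76.5 %
right-handed product, of the whole charge: 11.8 %
reacted: 61.8 %
excess: 61.8 %

For the early sample of the flask, at 5.0 h, we borrow a rough figure from another run and a later time: the blue reading after 0.625 d gives 98.0 %, though its right-handed product of 0.4 % lies within the scatter.

The forecast says, in the order asked, 98 %, 62 % and 62 %, on the ground that the right-handed substrate reacts “hardly at all until the left-handed is gone”.

The flask gives 98.8 %, 62.9 % and 61.4 %.

    partner + catalyst + left-handed substrate → catalyst + left-handed product (k = 986 M⁻² h⁻¹)
    2 partner → self-condensation product (k = 0.434 M⁻¹ h⁻¹)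
    gas ⇌ partner, rate k3*(csat - [partner]) (kL = 1.98 h⁻¹)
    partner + catalyst + right-handed substrate → catalyst + right-handed product (k = 5.19 M⁻² h⁻¹)
    partner → decomposed reagent (k = 0.0253 h⁻¹)

At 10.0 d the flask keeps 0 % of its left-handed substrate and 77 % of its right-handed substrate, and the fraction-left constant had given 76.5 % for the latter. In a second flask, the same but with 0.0072 M catalyst, the constant scales to 0.0161 d⁻¹, which leaves 85.1 % of the right-handed substrate and gives an excess of 74.1 %. Computed, that second flask keeps 86 % of its right-handed substrate, with excess 74.8 % and 57.2 % reacted.

Readings and results are simulated with made-up constants; scatter was added.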